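**Retrosynthetic overview**
1. Target 17 ⇐ 16 by cleavage of two MOM acetals; 16 ⇐ aryl bromide 14 + isoprene 15, cutting the dihydrofuran ring (O1, C2, C3, C3a, C7a) at both C3–C3a and O1–C2 (enantioselective Pd-catalysed Heck/Tsuji–Trost [3+2] heteroannulation).
2. Enabling feature: C3, C2 and the three isopropenyl carbons are one intact isoprene unit with an allylic C2–O1 bond, and O1 on C7a is ortho to C3a and para to the acyl-bearing C5. O1/C3a are therefore the oxygen and carbon of an ortho-bromophenol, and with O4 and O6 masked as MOM ethers O1 is the only free oxygen next to C–Br.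
3. 14 ⇐ bromophenol 11 + pyrone 3 + one CH2 (Mannich/methide coupling with Eschenmoser's salt builds the C7–CH2–pyrone bridge).
4. 11 ⇐ phloroglucinol 5 + (R)-2-methylbutanoic acid 4 (Friedel–Crafts acylation, para-O-benzylation, ortho-O-MOM protection, debenzylation, bromination); 3 ⇐ pentan-3-one 1 + malonyl dichloride 2.
5. Order of rings: benzene ring bought with 5, pyrone ring closed in step 1, dihydrofuran ring closed last in step 8.

Key step: step 8

Assumption: (R)-2-methylbutanoic acid 4 is taken as a purchasable single enantiomer; CIP analysis of the target gives (R) at C2 of the dihydrofuran and (R) at the alpha-carbon of the 2-methylbutanoyl group.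

Step 1
Reactants: 1 pentan-3-one; 2 malonyl dichloride
Product: 3 6-ethyl-4-hydroxy-5-methyl-2H-pyran-2-one
Conditions: neat (ketone in excess), rt, 2–3 d with venting of HCl; trituration with Et2O
Reagents that add atoms: none
Why: Ketone–malonyl dichloride pyrone synthesis, in which C-acylation of the enol of pentan-3-one and lactonising O-acylation of the resulting diketone enol should give the 4-hydroxy-2-pyrone with loss of two HCl; no stereocentre is formed.

Step 2
Reactants: 4 (R)-2-methylbutanoic acid; 5 phloroglucinol
Product: 7 (2R)-2-methyl-1-(2,4,6-trihydroxyphenyl)butan-1-one, via acid chloride 6 (not isolated)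
Conditions: a) (COCl)2, cat. DMF, CH2Cl2, 0 °C to rt, evaporation; b) 5, AlCl3 (4 equiv), CH2Cl2/PhNO2, 0 to 40 °C; aq. HCl
Reagents that add atoms: none
Why: Friedel–Crafts acylation of the threefold-symmetric triol can give only one mono-ketone, whose acyl group slows a second acylation, and the base-free acid chloride/acylium conditions are expected to leave the alpha-stereocentre of 4 untouched (enantiomeric purity to be checked at this stage).

Step 3
Reactants: 7 (2R)-2-methyl-1-(2,4,6-trihydroxyphenyl)butan-1-one
Product: 8 (2R)-1-[4-(benzyloxy)-2,6-dihydroxyphenyl]-2-methylbutan-1-one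
Conditions: BnBr (1.0 equiv), K2CO3 (1.1 equiv), DMF, 0 °C to rt
Reagents that add atoms: benzyl bromide, BrCc1ccccc1
Why: Williamson etherification should be selective for the 4-OH, which is the most acidic phenol (para to the ketone) and the only one not held in a chelate hydrogen bond to the carbonyl.

Step 4
Reactants: 8 (2R)-1-[4-(benzyloxy)-2,6-dihydroxyphenyl]-2-methylbutan-1-one
Product: 9 (2R)-1-[4-(benzyloxy)-2,6-bis(methoxymethoxy)phenyl]-2-methylbutan-1-one
Conditions: NaH (2.1 equiv), DMF, 0 °C; then MOMCl (2.5 equiv), 0 °C to rt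
Reagents that add atoms: chloromethyl methyl ether (MOMCl), COCCl
Why: Williamson-type O-alkylation of the two chelated ortho-phenoxides with the hard electrophile MOMCl after full deprotonation, the base being limited to what the two phenols consume so that the alpha-CH of the ketone is not deprotonated.

Step 5
Reactants: 9 (2R)-1-[4-(benzyloxy)-2,6-bis(methoxymethoxy)phenyl]-2-methylbutan-1-one
Product: 10 (2R)-1-[4-hydroxy-2,6-bis(methoxymethoxy)phenyl]-2-methylbutan-1-one
Conditions: H2 (1 atm), 10% Pd/C, EtOAc, rt
Reagents that add atoms: none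
Why: Hydrogenolysis of the aryl benzyl ether should free only the para-phenol, since the MOM acetals and the hindered, twisted aryl ketone are inert under one atmosphere of hydrogen.

Step 6
Reactants: 10 (2R)-1-[4-hydroxy-2,6-bis(methoxymethoxy)phenyl]-2-methylbutan-1-one
Product: 11 (2R)-1-[3-bromo-4-hydroxy-2,6-bis(methoxymethoxy)phenyl]-2-methylbutan-1-one
Conditions: NBS (1.0 equiv), CH2Cl2, −40 to 0 °C
Reagents that add atoms: N-bromosuccinimide, O=C1CCC(=O)N1Br
Why: Electrophilic aromatic bromination ortho to the free phenol, where the two ortho carbons are equivalent and the para position is blocked, so one equivalent of NBS at low temperature should stop at the mono-bromide.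

Step 7
Reactants: 3 6-ethyl-4-hydroxy-5-methyl-2H-pyran-2-one; 11 (2R)-1-[3-bromo-4-hydroxy-2,6-bis(methoxymethoxy)phenyl]-2-methylbutan-1-one
Product: 14 (2R)-1-[3-bromo-5-[(6-ethyl-4-hydroxy-5-methyl-2-oxo-2H-pyran-3-yl)methyl]-4-hydroxy-2,6-bis(methoxymethoxy)phenyl]-2-methylbutan-1-one, via pyrone Mannich base 12 (not isolated), via pyrone methide 13 (not isolated)
Conditions: 3, N,N-dimethylmethyleneiminium iodide (1.05 equiv), MeCN, rt; then 11 (1.2 equiv), 70 °C
Reagents that add atoms: Eschenmoser's salt (N,N-dimethylmethyleneiminium iodide), C=[N+](C)C.[I-]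
Why: Mannich aminomethylation of the pyrone at C3, thermal loss of dimethylamine to the 3-methylidene-pyran-2,4-dione and Friedel–Crafts-type conjugate addition of the phenol through its only free ring carbon, the tactic established for methylene-bridged pyrone–acylphloroglucinol dimers.

Step 8
Reactants: 14 (2R)-1-[3-bromo-5-[(6-ethyl-4-hydroxy-5-methyl-2-oxo-2H-pyran-3-yl)methyl]-4-hydroxy-2,6-bis(methoxymethoxy)phenyl]-2-methylbutan-1-one; 15 isoprene
Product: 16 (2R)-1-[(2R)-7-[(6-ethyl-4-hydroxy-5-methyl-2-oxo-2H-pyran-3-yl)methyl]-4,6-bis(methoxymethoxy)-2-(prop-1-en-2-yl)-2,3-dihydro-1-benzofuran-5-yl]-2-methylbutan-1-one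
Conditions: Pd2(dba)3·CHCl3 (5 mol %), chiral sulfinamide–monophosphine ligand of the TY-Phos type (20 mol %, enantiomer giving the (R) ring), PhONa (3 equiv), isoprene (10 equiv), CH2Cl2, 40 °C, sealed tube
Reagents that add atoms: none
Why: Zerovalent palladium inserts into the C–Br bond of 14, the aryl–palladium adds across the unsubstituted vinyl end of isoprene (aryl to the terminal CH2, which becomes C3) to give a π-allylpalladium over the remaining three carbons, and the neighbouring phenoxide attacks the internal allyl terminus anti to the metal to form O1–C2 and release the catalyst. The closest known reaction is the palladium-catalysed heteroannulation of 2-halophenols with 1,3-dienes (Larock annulation) in its enantioselective Heck/Tsuji–Trost form with chiral sulfinamide–phosphine ligands, which converts simple 2-bromophenols and isoprene into 2-isopropenyl-2,3-dihydrobenzofurans of the tremetone type. The dihydrofuran ring is closed in a formal [3+2] manner, C3–C3a by intermolecular carbopalladation and then O1–C2 by 5-exo allylic substitution, the seven-membered alternative through the far CH2 terminus being disfavoured. The stereocentre C2 is set under catalyst control in the C–O bond-forming attack on the π-allyl, whose faces interconvert by η3–η1–η3 slippage through the unsubstituted CH2 terminus, so the chosen ligand enantiomer (sense to be fixed first on 2-bromophenol plus isoprene as a model) should deliver the (R) centre irrespective of the remote (R) side-chain centre. The step needs regioselective diene insertion (secured by the slower-inserting 1,1-disubstituted end of isoprene), a single oxygen nucleophile (secured because the other oxygen flanking C–Br is a MOM ether and the pyrone hydroxyl cannot reach the allyl unit in a small ring) and a single reacting C–Br bond, while the para-acyl group makes the phenoxide a stabilised nucleophile and the ring less electron-rich for oxidative addition.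

Step 9
Reactants: 16 (2R)-1-[(2R)-7-[(6-ethyl-4-hydroxy-5-methyl-2-oxo-2H-pyran-3-yl)methyl]-4,6-bis(methoxymethoxy)-2-(prop-1-en-2-yl)-2,3-dihydro-1-benzofuran-5-yl]-2-methylbutan-1-one
Product: 17 (2R)-1-[(2R)-7-[(6-ethyl-4-hydroxy-5-methyl-2-oxo-2H-pyran-3-yl)methyl]-4,6-dihydroxy-2-(prop-1-en-2-yl)-2,3-dihydro-1-benzofuran-5-yl]-2-methylbutan-1-one
Conditions: 3 M aq. HCl (few equiv), MeOH, rt to 40 °C, monitored; NaHCO3 quench
Reagents that add atoms: none
Why: Acid-catalysed transacetalisation of the two MOM ethers, which the ortho carbonyl activates, under conditions expected to spare the 1,1-disubstituted alkene (its cation would be destabilised by the adjacent C–O bond) and the weakly basic, ketone-conjugated aryl ether oxygen.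

**Compound list**
1 | pentan-3-one | CCC(=O)CC | starting material
2 | malonyl dichloride | ClC(=O)CC(=O)Cl | starting material
3 | 6-ethyl-4-hydroxy-5-methyl-2H-pyran-2-one | O=c1cc(O)c(C)c(CC)o1 | intermediate
4 | (R)-2-methylbutanoic acid | CC[C@@H](C)C(=O)O | starting material
5 | phloroglucinol (benzene-1,3,5-triol) | Oc1cc(O)cc(O)c1 | starting material
6 | (R)-2-methylbutanoyl chloride | CC[C@@H](C)C(=O)Cl | intermediate
7 | (2R)-2-methyl-1-(2,4,6-trihydroxyphenyl)butan-1-one | CC[C@@H](C)C(=O)c1c(O)cc(O)cc1O | intermediate
8 | (2R)-1-[4-(benzyloxy)-2,6-dihydroxyphenyl]-2-methylbutan-1-one | CC[C@@H](C)C(=O)c1c(O)cc(OCc2ccccc2)cc1O | intermediate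
9 | (2R)-1-[4-(benzyloxy)-2,6-bis(methoxymethoxy)phenyl]-2-methylbutan-1-one | CC[C@@H](C)C(=O)c1c(OCOC)cc(OCc2ccccc2)cc1OCOC | intermediate
10 | (2R)-1-[4-hydroxy-2,6-bis(methoxymethoxy)phenyl]-2-methylbutan-1-one | CC[C@@H](C)C(=O)c1c(OCOC)cc(O)cc1OCOC | intermediate
11 | (2R)-1-[3-bromo-4-hydroxy-2,6-bis(methoxymethoxy)phenyl]-2-methylbutan-1-one | CC[C@@H](C)C(=O)c1c(OCOC)c(Br)c(O)cc1OCOC | intermediate
12 | 3-[(dimethylamino)methyl]-6-ethyl-4-hydroxy-5-methyl-2H-pyran-2-one (pyrone Mannich base) | CN(C)Cc1c(O)c(C)c(CC)oc1=O | intermediate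
13 | 6-ethyl-5-methyl-3-methylidene-2H-pyran-2,4(3H)-dione (pyrone methide) | C=C1C(=O)OC(CC)=C(C)C1=O | intermediate
14 | (2R)-1-[3-bromo-5-[(6-ethyl-4-hydroxy-5-methyl-2-oxo-2H-pyran-3-yl)methyl]-4-hydroxy-2,6-bis(methoxymethoxy)phenyl]-2-methylbutan-1-one | CC[C@@H](C)C(=O)c1c(OCOC)c(Br)c(O)c(Cc2c(O)c(C)c(CC)oc2=O)c1OCOC | intermediate
15 | isoprene (2-methylbuta-1,3-diene) | C=CC(C)=C | starting material
16 | (2R)-1-[(2R)-7-[(6-ethyl-4-hydroxy-5-methyl-2-oxo-2H-pyran-3-yl)methyl]-4,6-bis(methoxymethoxy)-2-(prop-1-en-2-yl)-2,3-dihydro-1-benzofuran-5-yl]-2-methylbutan-1-one | C=C(C)[C@H]1Cc2c(OCOC)c(C(=O)[C@H](C)CC)c(OCOC)c(Cc3c(O)c(C)c(CC)oc3=O)c2O1 | intermediate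
17 | (2R)-1-[(2R)-7-[(6-ethyl-4-hydroxy-5-methyl-2-oxo-2H-pyran-3-yl)methyl]-4,6-dihydroxy-2-(prop-1-en-2-yl)-2,3-dihydro-1-benzofuran-5-yl]-2-methylbutan-1-one | C=C(C)[C@H]1Cc2c(O)c(C(=O)[C@H](C)CC)c(O)c(Cc3c(O)c(C)c(CC)oc3=O)c2O1 | target

**Step count:** 9 steps in total. Longest linear sequence: 8 steps (steps 2 to 9, from 4 and 5 to 17); step 1 is a one-step branch.

**Steps most likely to fail**

1. Step 8. Oxidative addition and carbopalladation at an aryl bromide flanked by two oxygens may be slow, so that protodebromination or simple Heck diene formation takes over, and the facial discrimination in the C–O closure may be insufficient. The fallback sets out from 14 and comes back at 16, closing the same ring by C–O bond formation only. Stille coupling of 14 with allyltributylstannane (Pd(PPh3)4, LiCl, DMF, 90 °C) should give the allyl arene F1. Cross-metathesis of F1 with 2-methylallyl methyl carbonate (second-generation Hoveyda–Grubbs catalyst, CH2Cl2, 40 °C) should give the (E)-allylic methyl carbonate F2. Intramolecular Trost asymmetric allylic etherification of F2 (Pd2(dba)3·CHCl3, DACH-phenyl Trost ligand, CH2Cl2, rt) should then form O1–C2 and return 16; this cyclisation of 2-(4-carbonate-3-methylbut-2-enyl)phenols to 2-isopropenyl-dihydrobenzofurans is known chemistry.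

2. Step 7. The methide may be intercepted by unreacted pyrone (symmetrical bis-pyronylmethane) or by the phenol oxygen, and C-alkylation of the bromine-deactivated, hindered phenol may be slow. The fallback sets out from 11 and comes back at 14 with the polarity of the bridge-forming step reversed. Aminomethylation of 11 with Eschenmoser's salt ortho to the free phenol (MeCN, rt; NaHCO3) should give the arene Mannich base F3. Heating F3 with pyrone 3 (1,4-dioxane, 100 °C) should expel dimethylamine to an ortho-quinone methide of the arene, which the nucleophilic C3 of the pyrone captures to give 14.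

3. Step 9. Acid may open the allylic aryl ether or add across the isopropenyl group before both acetals are cleaved. The fallback sets out from 14 and comes back at 17 by removing the acetals before the acid-sensitive ring exists. Treatment of 14 with 3 M aq. HCl in MeOH should give the unprotected bromo-phenol F4. The Heck/Tsuji–Trost annulation of step 8 is then run on F4 with isoprene and should give 17 directly. The choice of oxygen would then rest on the higher acidity of the hydroxyl para to the acyl group, the ortho hydroxyl next to C–Br being chelated to the ketone.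

**Further compounds**
F1 | step 8 | (2R)-1-[3-[(6-ethyl-4-hydroxy-5-methyl-2-oxo-2H-pyran-3-yl)methyl]-4-hydroxy-2,6-bis(methoxymethoxy)-5-(prop-2-en-1-yl)phenyl]-2-methylbutan-1-one | CC[C@@H](C)C(=O)c1c(OCOC)c(CC=C)c(O)c(Cc2c(O)c(C)c(CC)oc2=O)c1OCOC
F2 | step 8 | (2E)-4-[3-[(6-ethyl-4-hydroxy-5-methyl-2-oxo-2H-pyran-3-yl)methyl]-2-hydroxy-4,6-bis(methoxymethoxy)-5-[(2R)-2-methylbutanoyl]phenyl]-2-methylbut-2-en-1-yl methyl carbonate | CC[C@@H](C)C(=O)c1c(OCOC)c(C/C=C(\C)COC(=O)OC)c(O)c(Cc2c(O)c(C)c(CC)oc2=O)c1OCOC
F3 | step 7 | (2R)-1-[3-bromo-5-[(dimethylamino)methyl]-4-hydroxy-2,6-bis(methoxymethoxy)phenyl]-2-methylbutan-1-one | CC[C@@H](C)C(=O)c1c(OCOC)c(Br)c(O)c(CN(C)C)c1OCOC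
F4 | step 9 | (2R)-1-[3-bromo-5-[(6-ethyl-4-hydroxy-5-methyl-2-oxo-2H-pyran-3-yl)methyl]-2,4,6-trihydroxyphenyl]-2-methylbutan-1-one | CC[C@@H](C)C(=O)c1c(O)c(Br)c(O)c(Cc2c(O)c(C)c(CC)oc2=O)c1O
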